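**Plan**

- Retrosynthesis, pyran numbering O1, C2 (CH3), C3 (CH2OH), C4 (CH2CO2R), C5 (CO2Me), C6: first C3–CH2OH is traced back to C3–CHO. Then the O1–C2 bond is cut: O1–C2(CH3)–C3–CHO is a β-alkoxy aldehyde, the retron of an oxa-Michael addition, and O1–C6H=C5(CO2Me) is the enol of a formylacetate.
- This opens the ring to the (E)-ethylidene enal/formylacetate enol, the open dialdehyde form of the secoiridoid aglycone as in the presumed biosynthesis. The enol is stored in an enol δ-lactone (temporary ring), cut at the side-chain ester C–O bond to release hydroxytyrosol.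
- The lactone comes from a lactol and that from a thioester aldehyde; the C4–C5 bond is cut (Michael) to a thiomalonate and a 2,4-dienal, and the dienal is cut (Heck) to acrolein and the acetal of (Z)-2-iodobut-2-enal.
- Forward: the chain is joined first (Heck, Michael), then the temporary lactol/enol lactone ring is made. The 3,4-dihydro-2H-pyran, the only ring of the skeleton, is closed last in a one-pot acyl transfer/unmasking/6-endo oxa-Michael ring switch, and the aldehyde helper is reduced.
- Stereochemistry: C4 by catalyst control (iminium Michael addition with an (S)-diarylprolinol silyl ether). C2 and C3 arise in the key step under control of C4 (allylic strain in the E-ethylidene enal, equilibrating protonation next to the aldehyde).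

Key step: step 8

Remark: the malonyl carbon of the Michael adduct and the anomeric carbon of the lactol are carried as mixtures, because both centres become sp2 before the key step.

**Route**

Step 1
Reactants: 1 (E)-but-2-enal
Product: 2 (Z)-2-iodobut-2-enal
Conditions: I2, K2CO3, 4-(dimethylamino)pyridine (20 mol%), THF/H2O (1:1), rt
Reagents that add atoms: iodine, II
Why: α-iodination of an enal by amine-catalysed conjugate addition, iodination of the enolate and elimination (Baylis–Hillman-type activation) should give the α-iodo enal as the more stable (Z) isomer, with iodine and methyl cis.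

Step 2
Reactants: 2 (Z)-2-iodobut-2-enal
Product: 3 (Z)-2-iodo-1,1-dimethoxybut-2-ene
Conditions: HC(OMe)3, MeOH, 4-toluenesulfonic acid monohydrate (1 mol%), rt
Reagents that add atoms: trimethyl orthoformate, COC(OC)OC
Why: acid-catalysed acetalisation with an orthoester as water scavenger masks this aldehyde, so that later only the new enal can form an iminium ion, and leaves the alkene geometry untouched.

Step 3
Reactants: 3 (Z)-2-iodo-1,1-dimethoxybut-2-ene; 4 prop-2-enal (acrolein)
Product: 5 (2E,4E)-4-(dimethoxymethyl)hexa-2,4-dienal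
Conditions: Pd(OAc)2 (5 mol%), NaHCO3, Bu4NCl, DMF, 40 °C
Reagents that add atoms: none
Why: Heck reaction under ligand-free phase-transfer conditions, in which oxidative addition of the alkenyl iodide to zerovalent palladium with retention, insertion of acrolein at its terminal carbon and syn β-hydride elimination should give the (2E,4E)-dienal.

Step 4
Reactants: 6 methyl 3-chloro-3-oxopropanoate; 7 ethanethiol
Product: 8 methyl 3-(ethylsulfanyl)-3-oxopropanoate
Conditions: pyridine, CH2Cl2, 0 °C
Reagents that add atoms: none
Why: acylation of a thiol by an acid chloride (Schotten–Baumann-type thioesterification) gives the mixed malonate whose thioester can later be reduced selectively.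

Step 5
Reactants: 5 (2E,4E)-4-(dimethoxymethyl)hexa-2,4-dienal; 8 methyl 3-(ethylsulfanyl)-3-oxopropanoate
Product: 9 methyl (3R,4E)-4-(dimethoxymethyl)-2-[(ethylsulfanyl)carbonyl]-3-(2-oxoethyl)hex-4-enoate (epimers at C2)
Conditions: (S)-2-{bis[3,5-bis(trifluoromethyl)phenyl][(trimethylsilyl)oxy]methyl}pyrrolidine (10 mol%), EtOH, 0 °C
Reagents that add atoms: none
Why: iminium-catalysed asymmetric Michael addition of a malonate-type donor to an enal, in which the bulky group of the (S)-diarylprolinol silyl ether blocks one face of the (E)-iminium ion so that the donor should add to the Si face of C3 and set the future C4 of the pyran, while the substituents at C4 and C5 of the dienal disfavour 1,6-addition.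

Step 6
Reactants: 9 methyl (3R,4E)-4-(dimethoxymethyl)-2-[(ethylsulfanyl)carbonyl]-3-(2-oxoethyl)hex-4-enoate
Product: 11 methyl (4S)-4-[(1E)-1-(dimethoxymethyl)prop-1-en-1-yl]-2-hydroxy-3,4-dihydro-2H-pyran-5-carboxylate (both anomers), via formylacetate dialdehyde 10 (not isolated)
Conditions: Et3SiH, Pd/C (10 wt% Pd), acetone, rt
Reagents that add atoms: none
Why: Fukuyama reduction converts only the thioester into an aldehyde, and the resulting formylacetate enol should close spontaneously on the other aldehyde to the six-membered lactol, the form that secoiridoid aglycones of this type adopt.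

Step 7
Reactants: 11 methyl (4S)-4-[(1E)-1-(dimethoxymethyl)prop-1-en-1-yl]-2-hydroxy-3,4-dihydro-2H-pyran-5-carboxylate
Product: 12 methyl (4S)-4-[(1E)-1-(dimethoxymethyl)prop-1-en-1-yl]-2-oxo-3,4-dihydro-2H-pyran-5-carboxylate
Conditions: Ag2CO3 on Celite, toluene, 80 °C
Reagents that add atoms: none
Why: Fetizon oxidation of a lactol to a lactone under neutral conditions should give the enol δ-lactone without touching the acetal, the alkene or the stereocentre.

Step 8
Reactants: 12 methyl (4S)-4-[(1E)-1-(dimethoxymethyl)prop-1-en-1-yl]-2-oxo-3,4-dihydro-2H-pyran-5-carboxylate; 13 2-(3,4-dihydroxyphenyl)ethanol (hydroxytyrosol)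
Product: 16 methyl (2S,3S,4S)-4-{2-[2-(3,4-dihydroxyphenyl)ethoxy]-2-oxoethyl}-3-formyl-2-methyl-3,4-dihydro-2H-pyran-5-carboxylate, via ring-opened enol acetal 14 (not isolated), via open dialdehyde enol 15 (not isolated)
Conditions: 4-(dimethylamino)pyridine (10 mol%), MeCN, rt, argon; then 1 M aq HCl, THF, 0 °C to rt; then NaH2PO4/Na2HPO4 buffer (pH 6.5), rt
Reagents that add atoms: water, O
Why: The nucleophilic catalyst adds to the lactone carbonyl of 12, the acylpyridinium ion is taken by the primary hydroxyl group of 13 and the formylacetate enol is set free (14); dilute acid then hydrolyses the dimethyl acetal to the (E)-ethylidene enal 15, whose enol oxygen adds to the β-carbon of the enal before the new aldehyde enol is protonated at C3. The closest known reaction types are the alcoholysis of 3,4-dihydropyran-2-ones and the ring switch that oleoside-type secoiridoid aglycones undergo after enzymatic loss of glucose, so the step copies the presumed biosynthesis. The ring is closed in the 6-endo-trig mode (oxa-Michael); attack by carbon C5 instead of oxygen is excluded because it would give a four-membered ring. C2 is controlled by the stereocentre C4: allylic 1,3-strain between the ethylidene methyl group and C4 holds the C4–H bond in the plane of the enal, so the enol arm reaches the face opposite to the CH2CO2R chain and the methyl group ends trans to that chain. C3 is set by protonation and equilibration next to the aldehyde, which should favour the half-chair with the formyl group trans to the C4 chain (both pseudoaxial, the C2 methyl equatorial), free of allylic 1,2-strain with the C5 ester. The step needs acylation of the aliphatic hydroxyl in the presence of the catechol, which the higher nucleophilicity of the primary alcohol and the ready transfer of any aryl ester to it under the same catalyst should secure.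

Step 9
Reactants: 16 methyl (2S,3S,4S)-4-{2-[2-(3,4-dihydroxyphenyl)ethoxy]-2-oxoethyl}-3-formyl-2-methyl-3,4-dihydro-2H-pyran-5-carboxylate
Product: 17 methyl (2S,3R,4S)-4-{2-[2-(3,4-dihydroxyphenyl)ethoxy]-2-oxoethyl}-3-(hydroxymethyl)-2-methyl-3,4-dihydro-2H-pyran-5-carboxylate
Conditions: NaBH4, MeOH, −20 °C; then AcOH
Reagents that add atoms: none
Why: chemoselective borohydride reduction of an aldehyde in the presence of two esters and an enol ether should give the primary alcohol with the three stereocentres unchanged (the descriptor at C3 changes only by the priority rules), and the cold acidic quench avoids lactonisation of the new alcohol onto the side-chain ester.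

**Compound list**

1 | (E)-but-2-enal (crotonaldehyde) | C/C=C/C=O | starting material
2 | (Z)-2-iodobut-2-enal | C/C=C(\I)C=O | intermediate
3 | (Z)-2-iodo-1,1-dimethoxybut-2-ene | C/C=C(\I)C(OC)OC | intermediate
4 | prop-2-enal (acrolein) | C=CC=O | starting material
5 | (2E,4E)-4-(dimethoxymethyl)hexa-2,4-dienal | C/C=C(\C=C\C=O)C(OC)OC | intermediate
6 | methyl 3-chloro-3-oxopropanoate | COC(=O)CC(Cl)=O | starting material
7 | ethanethiol | CCS | starting material
8 | methyl 3-(ethylsulfanyl)-3-oxopropanoate | CCSC(=O)CC(=O)OC | intermediate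
9 | methyl (3R,4E)-4-(dimethoxymethyl)-2-[(ethylsulfanyl)carbonyl]-3-(2-oxoethyl)hex-4-enoate (epimers at C2) | CCSC(=O)C(C(=O)OC)[C@H](/C(=C\C)C(OC)OC)CC=O | intermediate
10 | methyl (3R,4E)-4-(dimethoxymethyl)-2-formyl-3-(2-oxoethyl)hex-4-enoate (epimers at C2) | COC(=O)C(C=O)[C@H](/C(=C\C)C(OC)OC)CC=O | intermediate (not isolated)
11 | methyl (4S)-4-[(1E)-1-(dimethoxymethyl)prop-1-en-1-yl]-2-hydroxy-3,4-dihydro-2H-pyran-5-carboxylate (both anomers) | COC(=O)C1=COC(O)C[C@H]1/C(=C\C)C(OC)OC | intermediate
12 | methyl (4S)-4-[(1E)-1-(dimethoxymethyl)prop-1-en-1-yl]-2-oxo-3,4-dihydro-2H-pyran-5-carboxylate | COC(=O)C1=COC(=O)C[C@H]1/C(=C\C)C(OC)OC | intermediate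
13 | 2-(3,4-dihydroxyphenyl)ethanol (hydroxytyrosol) | OCCc1ccc(O)c(O)c1 | starting material
14 | 5-[2-(3,4-dihydroxyphenyl)ethyl] 1-methyl (2Z,3S)-3-[(1E)-1-(dimethoxymethyl)prop-1-en-1-yl]-2-(hydroxymethylidene)pentanedioate | COC(=O)/C(=C\O)[C@@H](CC(=O)OCCc1ccc(O)c(O)c1)/C(=C\C)C(OC)OC | intermediate (not isolated)
15 | 5-[2-(3,4-dihydroxyphenyl)ethyl] 1-methyl (2Z,3S)-2-(hydroxymethylidene)-3-[(2E)-1-oxobut-2-en-2-yl]pentanedioate | COC(=O)/C(=C\O)[C@@H](CC(=O)OCCc1ccc(O)c(O)c1)/C(C=O)=C\C | intermediate (not isolated)
16 | methyl (2S,3S,4S)-4-{2-[2-(3,4-dihydroxyphenyl)ethoxy]-2-oxoethyl}-3-formyl-2-methyl-3,4-dihydro-2H-pyran-5-carboxylate | COC(=O)C1=CO[C@@H](C)[C@@H](C=O)[C@@H]1CC(=O)OCCc1ccc(O)c(O)c1 | intermediate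
17 | methyl (2S,3R,4S)-4-{2-[2-(3,4-dihydroxyphenyl)ethoxy]-2-oxoethyl}-3-(hydroxymethyl)-2-methyl-3,4-dihydro-2H-pyran-5-carboxylate | COC(=O)C1=CO[C@@H](C)[C@@H](CO)[C@@H]1CC(=O)OCCc1ccc(O)c(O)c1 | target

**Step count and risks**

Total step count: 9. Longest linear sequence: 8 steps (steps 1, 2, 3, 5, 6, 7, 8, 9); step 4 is a one-step side branch.

The three steps most likely to fail:

1. Step 8 (key step). What may go wrong: acyl transfer to a phenolic hydroxyl, or conjugate attack at the enol carbon of the lactone instead of at its carbonyl group; also incomplete facial control in the ring closure or incomplete equilibration at C3, which would leave C2/C3 epimers. The fallback is stepwise, with a protected arene and a catalyst-controlled closure, and sets out from 12 and 13.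
   - Compound 13 is silylated on all three hydroxyl groups (tert-butyl(chloro)dimethylsilane, imidazole, DMF) to tert-butyl{2-[3,4-bis(tert-butyldimethylsilyloxy)phenyl]ethoxy}dimethylsilane F1.
   - The alkyl silyl ether alone is cleaved (pyridinium 4-toluenesulfonate, MeOH) to 2-[3,4-bis(tert-butyldimethylsilyloxy)phenyl]ethanol F2.
   - Alcohol F2 opens 12 under 4-(dimethylamino)pyridine catalysis to the isolated silyl-protected ring-opened enol acetal F3.
   - Aqueous CF3CO2H in CH2Cl2 at 0 °C unmasks the silyl-protected open dialdehyde enol F4. This is closed under iminium catalysis by a chiral primary amine salt, 9-amino-9-deoxy-epi-quinine bis(trifluoroacetate), or the pseudoenantiomeric quinidine-derived amine if that catalyst proves mismatched to C4. The catalyst, and not only the substrate, then directs the oxa-Michael face and the protonation of the enamine, which should give the silyl-protected pyran aldehyde F5.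
   - Et3N·3HF in THF removes both aryl silyl groups, and the route is rejoined at 16.

2. Step 5. What may go wrong: 1,6-addition or trienamine formation at the dienal, slow turnover at the hindered β-carbon with erosion of enantioselectivity, or acylation of the amine catalyst by the thioester. The fallback replaces iminium catalysis by chiral Lewis acid catalysis on a chelating acyl pyrazole and sets out from 3.
   - Heck coupling of 3 with 1-(3,5-dimethyl-1H-pyrazol-1-yl)prop-2-en-1-one under the conditions of step 3 gives (2E,4E)-4-(dimethoxymethyl)-1-(3,5-dimethyl-1H-pyrazol-1-yl)hexa-2,4-dien-1-one F6.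
   - Michael addition of 8 is catalysed by Ni(ClO4)2·6H2O and (S,S)-4,6-dibenzofurandiyl-2,2′-bis(4-phenyl-2-oxazoline) with 2,2,6,6-tetramethylpiperidine in THF. The acyl pyrazole chelates divalent nickel, and the ligand enantiomer is chosen so that the (3R) adduct results. This should give the thioester acyl pyrazole F7.
   - Fukuyama reduction (Et3SiH, Pd/C, acetone) converts F7 into the formylacetate acyl pyrazole F8. Its enol oxygen acylates itself on the activated amide with loss of 3,5-dimethylpyrazole (Et3N if needed).
   - This enol lactonisation rejoins the route at 12 and bypasses 5, 9, 10 and 11.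

3. Step 3. What may go wrong: oligomerisation of acrolein under the basic conditions and slow insertion at the hindered alkenylpalladium species, with loss of alkene geometry on prolonged heating. The fallback is a Stille coupling at the alcohol oxidation level followed by oxidation, and sets out from 3.
   - Coupling of 3 with (E)-3-(tributylstannyl)prop-2-en-1-ol (Pd(PPh3)4, CuI, DMF, rt) should give (2E,4E)-4-(dimethoxymethyl)hexa-2,4-dien-1-ol F9 with retention at both alkenes.
   - MnO2 in CH2Cl2 oxidises the allylic alcohol, and the route is rejoined at 5.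

**Further compounds**

F1 | step 8 | tert-butyl{2-[3,4-bis(tert-butyldimethylsilyloxy)phenyl]ethoxy}dimethylsilane | CC(C)(C)[Si](C)(C)OCCc1ccc(O[Si](C)(C)C(C)(C)C)c(O[Si](C)(C)C(C)(C)C)c1
F2 | step 8 | 2-[3,4-bis(tert-butyldimethylsilyloxy)phenyl]ethanol | OCCc1ccc(O[Si](C)(C)C(C)(C)C)c(O[Si](C)(C)C(C)(C)C)c1
F3 | step 8 | 5-{2-[3,4-bis(tert-butyldimethylsilyloxy)phenyl]ethyl} 1-methyl (2Z,3S)-3-[(1E)-1-(dimethoxymethyl)prop-1-en-1-yl]-2-(hydroxymethylidene)pentanedioate | COC(=O)/C(=C\O)[C@@H](CC(=O)OCCc1ccc(O[Si](C)(C)C(C)(C)C)c(O[Si](C)(C)C(C)(C)C)c1)/C(=C\C)C(OC)OC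
F4 | step 8 | 5-{2-[3,4-bis(tert-butyldimethylsilyloxy)phenyl]ethyl} 1-methyl (2Z,3S)-2-(hydroxymethylidene)-3-[(2E)-1-oxobut-2-en-2-yl]pentanedioate | COC(=O)/C(=C\O)[C@@H](CC(=O)OCCc1ccc(O[Si](C)(C)C(C)(C)C)c(O[Si](C)(C)C(C)(C)C)c1)/C(C=O)=C\C
F5 | step 8 | methyl (2S,3S,4S)-4-(2-{2-[3,4-bis(tert-butyldimethylsilyloxy)phenyl]ethoxy}-2-oxoethyl)-3-formyl-2-methyl-3,4-dihydro-2H-pyran-5-carboxylate | COC(=O)C1=CO[C@@H](C)[C@@H](C=O)[C@@H]1CC(=O)OCCc1ccc(O[Si](C)(C)C(C)(C)C)c(O[Si](C)(C)C(C)(C)C)c1
F6 | step 5 | (2E,4E)-4-(dimethoxymethyl)-1-(3,5-dimethyl-1H-pyrazol-1-yl)hexa-2,4-dien-1-one | C/C=C(\C=C\C(=O)n1nc(C)cc1C)C(OC)OC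
F7 | step 5 | methyl (3R,4E)-4-(dimethoxymethyl)-3-[2-(3,5-dimethyl-1H-pyrazol-1-yl)-2-oxoethyl]-2-[(ethylsulfanyl)carbonyl]hex-4-enoate (epimers at C2) | CCSC(=O)C(C(=O)OC)[C@H](/C(=C\C)C(OC)OC)CC(=O)n1nc(C)cc1C
F8 | step 5 | methyl (3R,4E)-4-(dimethoxymethyl)-3-[2-(3,5-dimethyl-1H-pyrazol-1-yl)-2-oxoethyl]-2-formylhex-4-enoate (epimers at C2) | COC(=O)C(C=O)[C@H](/C(=C\C)C(OC)OC)CC(=O)n1nc(C)cc1C
F9 | step 3 | (2E,4E)-4-(dimethoxymethyl)hexa-2,4-dien-1-ol | C/C=C(\C=C\CO)C(OC)OC
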